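**Plan**
- Retrosynthetic cuts: the two O-acyl bonds; then C4–C15 (the C4 methyl arises from a ring A 2,4-dione); then C2–C3 and C5–C10 together; the open chain so obtained is cut at C5=C6 (Wittig) and C7–C8 (aldol), and its butenolide is traced back to a furan.
- Enabling feature: O9–C9–C10–C1–C2(=O) is a γ-oxygenated ketone, so O9 and C2 can be tied as a butenolide that is not in the target. It offers C10=C1 as Michael acceptor and C2 as acylating carbon, and its ring fixes C10 and the cis ring fusion.
- Forward order: aldol, furan-to-butenolide, Wittig and hydrosilylation give a silyl enol ether; one step then closes ring B (C5 to C10, Michael) and ring A (C3 to C2, Claisen with lactone opening, O9 set free); C15, C4–H and the two esters follow.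
- Stereochemistry: C7 and C8 from the (R)-oxazolidinone syn-aldol; C9 by chelation-controlled reduction; C10 and C5 from the lactone tether; C4 by dissolving-metal reduction; the acyl stereocentre from (R)-2-methylbutanoic acid.

Key step: step 8

Remark: carbons are numbered as in eremophilane for all compounds (ring A = C1–C5 and C10, ring B = C5–C10, C14 on C5, C15 on C4, isopropenyl C11–C13 on C7); (R)-2-methylbutanoic acid and the ylide 10 are taken as purchasable.

Step 1
Reactants: 1 (R)-4-benzyloxazolidin-2-one; 2 3-methylbut-2-enoyl chloride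
Product: 3 (R)-4-benzyl-3-(3-methylbut-2-enoyl)oxazolidin-2-one
Conditions: n-BuLi, THF, −78 °C; then 2, −78 → 0 °C
Reagents that add atoms: none
Why: N-acylation of the lithiated oxazolidinone with the acid chloride (standard imide formation) installs the auxiliary that will control C7 and C8.

Step 2
Reactants: 3 (R)-4-benzyl-3-(3-methylbut-2-enoyl)oxazolidin-2-one; 4 furan-2-carbaldehyde
Product: 5 (R)-4-benzyl-3-[(2R)-2-[(R)-furan-2-yl(hydroxy)methyl]-3-methylbut-3-enoyl]oxazolidin-2-one
Conditions: Bu2BOTf, Et3N, CH2Cl2, −78 → 0 °C; then 4, −78 → 0 °C; H2O2, pH 7 buffer, MeOH, 0 °C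
Reagents that add atoms: none
Why: Evans syn-aldol reaction of the boron dienolate (formed by γ-deprotonation), which should react at its α-carbon through a closed chair transition state, so that the isopropenyl group appears by deconjugation and the (R)-benzyl auxiliary sets C7 (R) and C8 (R) syn.

Step 3
Reactants: 5 (R)-4-benzyl-3-[(2R)-2-[(R)-furan-2-yl(hydroxy)methyl]-3-methylbut-3-enoyl]oxazolidin-2-one
Product: 6 (R)-4-benzyl-3-[(2R)-2-[(R)-furan-2-yl(methoxymethoxy)methyl]-3-methylbut-3-enoyl]oxazolidin-2-one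
Conditions: MOMCl, i-Pr2NEt, Bu4NI (cat.), CH2Cl2, 0 °C → rt
Reagents that add atoms: chloromethyl methyl ether (MOMCl), COCCl
Why: Standard O-alkylation to the MOM ether gives an O8 group that is stable to base, hydride and fluoride, cannot migrate, and can chelate zinc in step 5.

Step 4
Reactants: 6 (R)-4-benzyl-3-[(2R)-2-[(R)-furan-2-yl(methoxymethoxy)methyl]-3-methylbut-3-enoyl]oxazolidin-2-one
Product: 7 (2S)-2-[(R)-furan-2-yl(methoxymethoxy)methyl]-3-methylbut-3-en-1-ol
Conditions: LiBH4, MeOH (1 equiv), Et2O, 0 °C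
Reagents that add atoms: none
Why: Reductive cleavage of the N-acyloxazolidinone by LiBH4 should give the primary alcohol and return the auxiliary, with furan, alkene and acetal inert and C7 untouched.

Step 5
Reactants: 7 (2S)-2-[(R)-furan-2-yl(methoxymethoxy)methyl]-3-methylbut-3-en-1-ol
Product: 9 (5S)-5-[(1R,2S)-2-(hydroxymethyl)-1-(methoxymethoxy)-3-methylbut-3-en-1-yl]furan-2(5H)-one, via hydroxybutenolide 8 (not isolated)
Conditions: O2, hν, tetraphenylporphyrin (cat.), i-Pr2NEt, CH2Cl2, −78 °C; then Zn(BH4)2, Et2O, −40 → 0 °C; then 1 M HCl, rt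
Reagents that add atoms: dioxygen, O=O
Why: [4+2] addition of singlet oxygen to the furan and amine-induced Kornblum–DeLaMare collapse of the endoperoxide give the hydroxybutenolide (ring tautomer of the (Z)-4-oxo-2-enoic acid), whose C9 ketone should be reduced under Cram-chelate control (zinc bridging the C9 carbonyl and the C8 MOM oxygen, hydride anti to C7) to the 8,9-anti alcohol, which lactonises on acidification.

Step 6
Reactants: 9 (5S)-5-[(1R,2S)-2-(hydroxymethyl)-1-(methoxymethoxy)-3-methylbut-3-en-1-yl]furan-2(5H)-one; 10 3-(triphenyl-λ5-phosphanylidene)butan-2-one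
Product: 12 (5S)-5-[(1R,2R,3E)-1-(methoxymethoxy)-4-methyl-5-oxo-2-(prop-1-en-2-yl)hex-3-en-1-yl]furan-2(5H)-one, via aldehyde 11 (not isolated)
Conditions: DMP, NaHCO3, CH2Cl2, 0 °C → rt; then 10, CH2Cl2, rt → 40 °C
Reagents that add atoms: none
Why: Dess–Martin oxidation gives the epimerisable α-branched aldehyde, which is trapped in the same flask by Wittig olefination with the ketone-stabilised ylide to give the (E)-α-methyl enone without added base.

Step 7
Reactants: 12 (5S)-5-[(1R,2R,3E)-1-(methoxymethoxy)-4-methyl-5-oxo-2-(prop-1-en-2-yl)hex-3-en-1-yl]furan-2(5H)-one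
Product: 13 (5S)-5-[(1R,2R,4Z)-1-(methoxymethoxy)-4-methyl-2-(prop-1-en-2-yl)-5-(triethylsilyloxy)hex-4-en-1-yl]furan-2(5H)-one
Conditions: Et3SiH, RhCl(PPh3)3 (2 mol %), benzene, 50 °C; filtration through neutral alumina
Reagents that add atoms: triethylsilane, CC[SiH](CC)CC
Why: Rhodium-catalysed 1,4-hydrosilylation of the s-cis enone places hydride on C6 and silicon on oxygen, fixing the enol ether at C5, whereas the butenolide (locked s-trans) and the 1,1-disubstituted alkene should react much more slowly.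

Step 8
Reactants: 13 (5S)-5-[(1R,2R,4Z)-1-(methoxymethoxy)-4-methyl-2-(prop-1-en-2-yl)-5-(triethylsilyloxy)hex-4-en-1-yl]furan-2(5H)-one
Product: 16 (5S,7R,8R,9S,10S)-2,9-bis(tert-butyldimethylsilyloxy)-8-(methoxymethoxy)-15-noreremophila-2,11-dien-4-one, via keto lactone 14 (not isolated), via hydroxy diketone 15 (not isolated)
Conditions: (Me2N)3S+ Me3SiF2− (TASF, 1.1 equiv), THF (0.01 M), −78 → 0 °C; then TBSOTf, 2,6-lutidine, −78 → 0 °C
Reagents that add atoms: tert-butyldimethylsilyl trifluoromethanesulfonate (TBSOTf), CC(C)(C)[Si](C)(C)OS(=O)(=O)C(F)(F)F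
Why: Fluoride removes the triethylsilyl group to give the metal-free C5 enolate, which adds to C10 of the butenolide (6-(enolexo)-exo-trig Michael addition, closing ring B); the lactone enolate then exchanges a proton with the C3 methyl group, and the C3 enolate attacks the lactone carbonyl C2 (6-(enolendo)-exo-trig acyl substitution of Claisen/Dieckmann type, closing ring A) through a 2-oxabicyclo[3.2.1]octane tetrahedral intermediate that expels the C9 alkoxide and leaves the stable 1,3-diketonate. The closest known reaction type is the consecutive Michael–Claisen [3+3] annulation of ketone enolates with α,β-unsaturated esters to cyclohexane-1,3-diones, here started from a fluoride-generated enolate as in fluoride-mediated Mukaiyama–Michael additions. C10 is set by the tether: the chain hangs from C9, so C5 can only reach the butenolide face syn to C8, which gives the cis-fused bicyclic lactone with H9 and H10 cis. C5 is set by the second closure: only the epimer with the acetyl group cis to C1 can bridge to the lactone carbonyl, because the tetrahedral intermediate needs the C10–C9 bond axial on ring A, which only the cis-decalin allows, and the other epimer can return by retro-Michael addition. The step needs C5 over C3 enolate regioselectivity (secured by the preformed silyl enol ether, and C3 attack on C10 would need an eight-membered ring), survival of the acidic C9–H (no external base, low temperature), and silylation of O2 and not O4 in the quench (O4 is flanked by the quaternary C5), which also caps the freed O9.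

Step 9
Reactants: 16 (5S,7R,8R,9S,10S)-2,9-bis(tert-butyldimethylsilyloxy)-8-(methoxymethoxy)-15-noreremophila-2,11-dien-4-one
Product: 18 (5S,7R,8R,9S,10S)-9-(tert-butyldimethylsilyloxy)-8-(methoxymethoxy)eremophila-3,11-dien-2-one, via tertiary carbinol 17 (not isolated)
Conditions: MeLi, CeCl3, THF, −78 °C; then 1 M HCl, THF, 0 °C → rt
Reagents that add atoms: methyllithium, [Li]C
Why: Stork–Danheiser sequence in which the organocerium reagent should add 1,2 to the hindered C4 carbonyl of the vinylogous silyl ester without enolisation, and aqueous acid then hydrolyses the enol silyl ether with loss of the tertiary allylic hydroxyl to give the 4-methyl-3-en-2-one, while the secondary silyl ether and the MOM ether survive.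

Step 10
Reactants: 18 (5S,7R,8R,9S,10S)-9-(tert-butyldimethylsilyloxy)-8-(methoxymethoxy)eremophila-3,11-dien-2-one
Product: 19 (4S,5R,7R,8R,9S,10S)-9-(tert-butyldimethylsilyloxy)-8-(methoxymethoxy)eremophil-11-en-2-one
Conditions: Li, NH3 (l), THF, t-BuOH (1 equiv), −78 °C; then NH4Cl
Reagents that add atoms: none
Why: Dissolving-metal conjugate reduction of the enone, in which C4 should be protonated axially, anti to the axial C14 methyl, so that C15 ends equatorial and cis to C14 (the more stable epimer, since the 4-epimer would hold C15 syn-axial to C9), with the isolated alkene and both ethers inert.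

Step 11
Reactants: 19 (4S,5R,7R,8R,9S,10S)-9-(tert-butyldimethylsilyloxy)-8-(methoxymethoxy)eremophil-11-en-2-one
Product: 20 (4S,5R,7R,8R,9S,10S)-9-hydroxy-8-(methoxymethoxy)eremophil-11-en-2-one
Conditions: TBAF, AcOH, THF, 0 °C → rt
Reagents that add atoms: none
Why: Fluoride-mediated silyl ether cleavage under acetic acid buffering frees O9 alone, and no silyl or acyl migration is possible because O8 is held as the MOM ether.

Step 12
Reactants: 20 (4S,5R,7R,8R,9S,10S)-9-hydroxy-8-(methoxymethoxy)eremophil-11-en-2-one; 21 (E)-2-methylbut-2-enoic acid (tiglic acid)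
Product: 22 (4S,5R,7R,8R,9S,10S)-8-(methoxymethoxy)-2-oxoeremophil-11-en-9-yl (E)-2-methylbut-2-enoate
Conditions: 21, 2,4,6-trichlorobenzoyl chloride, Et3N, toluene, rt; then 20, DMAP, rt → 50 °C
Reagents that add atoms: none
Why: Yamaguchi esterification through the mixed anhydride should acylate the hindered axial C9 hydroxyl, and the (E)-tiglate, being the stable geometric isomer, is kept.

Step 13
Reactants: 22 (4S,5R,7R,8R,9S,10S)-8-(methoxymethoxy)-2-oxoeremophil-11-en-9-yl (E)-2-methylbut-2-enoate
Product: 23 (4S,5R,7R,8R,9S,10S)-8-hydroxy-2-oxoeremophil-11-en-9-yl (E)-2-methylbut-2-enoate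
Conditions: Me2BBr, CH2Cl2, −78 °C; then NaHCO3 (aq), THF, 0 °C
Reagents that add atoms: none
Why: Lewis-acid acetal cleavage by the bromoborane (via the bromomethyl ether, hydrolysed on bicarbonate work-up) should remove the MOM group at low temperature without touching the ester, the ketone or the isopropenyl group, and the brief neutral work-up should keep the tiglate on O9.

Step 14
Reactants: 23 (4S,5R,7R,8R,9S,10S)-8-hydroxy-2-oxoeremophil-11-en-9-yl (E)-2-methylbut-2-enoate; 24 (R)-2-methylbutanoic acid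
Product: 25 (4S,5R,7R,8R,9S,10S)-8-[(2R)-2-methylbutanoyloxy]-2-oxoeremophil-11-en-9-yl (E)-2-methylbut-2-enoate
Conditions: 24, EDC·HCl, DMAP (cat.), CH2Cl2, 0 °C → rt
Reagents that add atoms: none
Why: Steglich esterification of the unhindered equatorial C8 hydroxyl under carbodiimide activation with catalytic DMAP should be faster than migration of the C9 tiglate and should not epimerise the α-stereocentre of the acid, completing the target.

**Compound list**
1 | (R)-4-benzyloxazolidin-2-one | O=C1N[C@H](Cc2ccccc2)CO1 | starting material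
2 | 3-methylbut-2-enoyl chloride | CC(C)=CC(=O)Cl | starting material
3 | (R)-4-benzyl-3-(3-methylbut-2-enoyl)oxazolidin-2-one | CC(C)=CC(=O)N1C(=O)OC[C@H]1Cc1ccccc1 | intermediate
4 | furan-2-carbaldehyde | O=Cc1ccco1 | starting material
5 | (R)-4-benzyl-3-[(2R)-2-[(R)-furan-2-yl(hydroxy)methyl]-3-methylbut-3-enoyl]oxazolidin-2-one | O=C(N1C(=O)OC[C@H]1Cc1ccccc1)[C@H](C(C)=C)[C@@H](O)c1ccco1 | intermediate
6 | (R)-4-benzyl-3-[(2R)-2-[(R)-furan-2-yl(methoxymethoxy)methyl]-3-methylbut-3-enoyl]oxazolidin-2-one | O=C(N1C(=O)OC[C@H]1Cc1ccccc1)[C@H](C(C)=C)[C@@H](OCOC)c1ccco1 | intermediate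
7 | (2S)-2-[(R)-furan-2-yl(methoxymethoxy)methyl]-3-methylbut-3-en-1-ol | OC[C@H](C(C)=C)[C@@H](OCOC)c1ccco1 | intermediate
8 | 5-hydroxy-5-[(1R,2S)-2-(hydroxymethyl)-1-(methoxymethoxy)-3-methylbut-3-en-1-yl]furan-2(5H)-one (both C5 epimers; ring tautomer of the (Z)-4-oxo-2-enoic acid) | OC[C@H](C(C)=C)[C@@H](OCOC)C1(O)OC(=O)C=C1 | intermediate
9 | (5S)-5-[(1R,2S)-2-(hydroxymethyl)-1-(methoxymethoxy)-3-methylbut-3-en-1-yl]furan-2(5H)-one | OC[C@H](C(C)=C)[C@@H](OCOC)[C@H]1OC(=O)C=C1 | intermediate
10 | 3-(triphenyl-λ5-phosphanylidene)butan-2-one | CC(=O)C(C)=P(c1ccccc1)(c1ccccc1)c1ccccc1 | starting material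
11 | (2R)-2-[(R)-(methoxymethoxy)[(2S)-5-oxo-2,5-dihydrofuran-2-yl]methyl]-3-methylbut-3-enal | O=C[C@H](C(C)=C)[C@@H](OCOC)[C@H]1OC(=O)C=C1 | intermediate
12 | (5S)-5-[(1R,2R,3E)-1-(methoxymethoxy)-4-methyl-5-oxo-2-(prop-1-en-2-yl)hex-3-en-1-yl]furan-2(5H)-one | CC(=O)/C(C)=C/[C@H](C(C)=C)[C@@H](OCOC)[C@H]1OC(=O)C=C1 | intermediate
13 | (5S)-5-[(1R,2R,4Z)-1-(methoxymethoxy)-4-methyl-2-(prop-1-en-2-yl)-5-(triethylsilyloxy)hex-4-en-1-yl]furan-2(5H)-one | C/C(O[Si](CC)(CC)CC)=C(\C)C[C@H](C(C)=C)[C@@H](OCOC)[C@H]1OC(=O)C=C1 | intermediate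
14 | (3aS,4S,6R,7R,7aS)-4-acetyl-7-(methoxymethoxy)-4-methyl-6-(prop-1-en-2-yl)hexahydro-1-benzofuran-2(3H)-one | C=C(C)[C@H]1C[C@](C)(C(C)=O)[C@@H]2CC(=O)O[C@@H]2[C@@H]1OCOC | intermediate
15 | (5S,7R,8R,9S,10S)-9-hydroxy-8-(methoxymethoxy)-15-noreremophil-11-ene-2,4-dione | C=C(C)[C@H]1C[C@@]2(C)[C@H](CC(=O)CC2=O)[C@H](O)[C@@H]1OCOC | intermediate
16 | (5S,7R,8R,9S,10S)-2,9-bis(tert-butyldimethylsilyloxy)-8-(methoxymethoxy)-15-noreremophila-2,11-dien-4-one | C=C(C)[C@H]1C[C@@]2(C)[C@H](CC(O[Si](C)(C)C(C)(C)C)=CC2=O)[C@H](O[Si](C)(C)C(C)(C)C)[C@@H]1OCOC | intermediate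
17 | (5S,7R,8R,9S,10S)-2,9-bis(tert-butyldimethylsilyloxy)-8-(methoxymethoxy)eremophila-2,11-dien-4-ol (both C4 epimers) | C=C(C)[C@H]1C[C@@]2(C)[C@H](CC(O[Si](C)(C)C(C)(C)C)=CC2(C)O)[C@H](O[Si](C)(C)C(C)(C)C)[C@@H]1OCOC | intermediate
18 | (5S,7R,8R,9S,10S)-9-(tert-butyldimethylsilyloxy)-8-(methoxymethoxy)eremophila-3,11-dien-2-one | C=C(C)[C@H]1C[C@@]2(C)[C@H](CC(=O)C=C2C)[C@H](O[Si](C)(C)C(C)(C)C)[C@@H]1OCOC | intermediate
19 | (4S,5R,7R,8R,9S,10S)-9-(tert-butyldimethylsilyloxy)-8-(methoxymethoxy)eremophil-11-en-2-one | C=C(C)[C@H]1C[C@@]2(C)[C@H](CC(=O)C[C@@H]2C)[C@H](O[Si](C)(C)C(C)(C)C)[C@@H]1OCOC | intermediate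
20 | (4S,5R,7R,8R,9S,10S)-9-hydroxy-8-(methoxymethoxy)eremophil-11-en-2-one | C=C(C)[C@H]1C[C@@]2(C)[C@H](CC(=O)C[C@@H]2C)[C@H](O)[C@@H]1OCOC | intermediate
21 | (E)-2-methylbut-2-enoic acid (tiglic acid) | C/C=C(\C)C(=O)O | starting material
22 | (4S,5R,7R,8R,9S,10S)-8-(methoxymethoxy)-2-oxoeremophil-11-en-9-yl (E)-2-methylbut-2-enoate | C=C(C)[C@H]1C[C@@]2(C)[C@H](CC(=O)C[C@@H]2C)[C@H](OC(=O)/C(C)=C/C)[C@@H]1OCOC | intermediate
23 | (4S,5R,7R,8R,9S,10S)-8-hydroxy-2-oxoeremophil-11-en-9-yl (E)-2-methylbut-2-enoate | C=C(C)[C@H]1C[C@@]2(C)[C@H](CC(=O)C[C@@H]2C)[C@H](OC(=O)/C(C)=C/C)[C@@H]1O | intermediate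
24 | (R)-2-methylbutanoic acid | CC[C@@H](C)C(=O)O | starting material
25 | (4S,5R,7R,8R,9S,10S)-8-[(2R)-2-methylbutanoyloxy]-2-oxoeremophil-11-en-9-yl (E)-2-methylbut-2-enoate | C=C(C)[C@H]1C[C@@]2(C)[C@H](CC(=O)C[C@@H]2C)[C@H](OC(=O)/C(C)=C/C)[C@@H]1OC(=O)[C@H](C)CC | target

Total step count: 14. Longest linear sequence: 14 steps (from 1 to 25).

**Steps most likely to fail**

Step 8. Proton transfer from the acidic γ-position C9–H of the butenolide to the metal-free enolate may outrun the Michael addition, which would scramble C9 or eliminate the C8 alkoxy group. The first ring closure may also favour the C5 epimer that cannot close ring A and fail to revert, or the sequence may stop after the first ring.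

Step 5. Hydride delivery to C9 may show poor facial selectivity because the carboxylate and the free primary hydroxyl compete with the C8 MOM oxygen for zinc, and hemiketal formation by that hydroxyl may slow the reduction. The fallback does the furan oxidation and the chelation-controlled reduction before the auxiliary is removed, so that no free hydroxyl is present. It sets out from 6, which is photo-oxygenated (O2, hν, tetraphenylporphyrin, i-Pr2NEt, CH2Cl2, −78 °C) to (R)-4-benzyl-3-[(2R)-2-[(R)-(2-hydroxy-5-oxo-2,5-dihydrofuran-2-yl)(methoxymethoxy)methyl]-3-methylbut-3-enoyl]oxazolidin-2-one F1. This is reduced with Zn(BH4)2 and lactonised with acid to (R)-4-benzyl-3-[(2R)-2-[(R)-(methoxymethoxy)[(2S)-5-oxo-2,5-dihydrofuran-2-yl]methyl]-3-methylbut-3-enoyl]oxazolidin-2-one F2. The N-acyloxazolidinone is then reduced directly to the aldehyde with Cp2Zr(H)Cl (THF, rt), a reagent that should leave the lactone alone. This gives aldehyde 11, which is treated with ylide 10 as in step 6, so the route is rejoined at 12.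

Step 10. Protonation of C4 may occur from the wrong face, or the C2 carbonyl may be over-reduced.

**Further compounds**
F1 | step 5 | (R)-4-benzyl-3-[(2R)-2-[(R)-(2-hydroxy-5-oxo-2,5-dihydrofuran-2-yl)(methoxymethoxy)methyl]-3-methylbut-3-enoyl]oxazolidin-2-one | O=C(N1C(=O)OC[C@H]1Cc1ccccc1)[C@H](C(C)=C)[C@@H](OCOC)C1(O)OC(=O)C=C1
F2 | step 5 | (R)-4-benzyl-3-[(2R)-2-[(R)-(methoxymethoxy)[(2S)-5-oxo-2,5-dihydrofuran-2-yl]methyl]-3-methylbut-3-enoyl]oxazolidin-2-one | O=C(N1C(=O)OC[C@H]1Cc1ccccc1)[C@H](C(C)=C)[C@@H](OCOC)[C@H]1OC(=O)C=C1
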